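Assumption: natural (+)-(3S,6E)-nerolidol is bought as the single enantiomer; its optical purity is carried unchanged into the target.

**Retrosynthetic overview**
1. Target 17 ⇐ (E)-alkenylquinone carbinol 14: the pyran ring (ring B) is closed last onto the preformed benzene ring (ring A) through the O1–C8a bond, by a light-gated hemiketal closure followed by reduction.
2. 14 ⇐ dimethoxyarene acid 13 (oxidative demethylation) ⇐ ester 12 ⇐ Heck coupling of vinyl carbinol 9 with aryl iodide 11.
3. 9 ⇐ Z-selective Still–Gennari olefination of aldehyde 5 with homoprenyl phosphonate 8.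
4. 5 ⇐ (3S,6E)-nerolidol 1 by cleavage of the terminal alkene; the carbinol carbon of 1 becomes C2 of the chromene, and its C–O bond is never broken.
5. Ring order: ring A is bought (10), ring B is formed in the last step.

**Route**

Step 1
Reactants: 1 (3S,6E)-nerolidol
Product: 3 (3S,6E)-10,11-epoxy-3,7,11-trimethyldodeca-1,6-dien-3-ol, via bromohydrin 2 (not isolated)
Conditions: NBS (1.1 equiv), THF/H2O (2:1), 0 °C; then K2CO3, MeOH, rt
Reagents that add atoms: water, O
Why: Terminal-selective bromohydrin formation and epoxide closure: in largely aqueous THF, NBS attacks the terminal trisubstituted alkene of a polyprenyl chain in preference to the internal alkene and the vinyl group, water opens the bromonium ion at the tertiary carbon, and K2CO3 closes the epoxide; C3 is untouched and the uncontrolled epoxide carbon is removed in step 2.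

Step 2
Reactants: 3 (3S,6E)-10,11-epoxy-3,7,11-trimethyldodeca-1,6-dien-3-ol
Product: 5 (4E,8S)-8-hydroxy-4,8-dimethyldeca-4,9-dienal, via triol 4 (not isolated)
Conditions: H5IO6 (1.2 equiv), THF/H2O (10:1), 0 °C, 30 min
Reagents that add atoms: none
Why: Periodic acid hydrolyses the epoxide to the vicinal diol and cleaves it in the same flask (glycol cleavage), releasing acetone; the aldehyde oxygen is the former epoxide oxygen, and the E-alkene, vinyl group and carbinol are unchanged at 0 °C.

Step 3
Reactants: 6 methyl 2-[bis(2,2,2-trifluoroethoxy)phosphoryl]acetate; 7 5-bromo-2-methylpent-2-ene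
Product: 8 methyl 2-[bis(2,2,2-trifluoroethoxy)phosphoryl]-6-methylhept-5-enoate
Conditions: NaH, DMF, 0 °C; then 7, NaI (cat.), 50 °C (6 in 1.5-fold excess)
Reagents that add atoms: none
Why: SN2 C-alkylation of the sodium phosphonoacetate by the primary homoallylic bromide with iodide catalysis, excess 6 suppressing dialkylation; the new centre is racemic and is destroyed in step 4.

Step 4
Reactants: 5 (4E,8S)-8-hydroxy-4,8-dimethyldeca-4,9-dienal; 8 methyl 2-[bis(2,2,2-trifluoroethoxy)phosphoryl]-6-methylhept-5-enoate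
Product: 9 methyl (2Z,6E,10S)-10-hydroxy-6,10-dimethyl-2-(4-methylpent-3-en-1-yl)dodeca-2,6,11-trienoate
Conditions: 8 (1.3 equiv), KN(SiMe3)2, 18-crown-6, THF, −78 °C; then 5, −78 °C
Reagents that add atoms: none
Why: Still–Gennari olefination: the trifluoroethyl phosphonate anion with a dissociated potassium counter-ion adds irreversibly and eliminates fast, placing the ester cis to the chain (2Z); the tertiary alcohol is not deprotonated by the stabilised anion and C10 is untouched.

Step 5
Reactants: 10 1,4-dimethoxy-2,3-dimethylbenzene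
Product: 11 1-iodo-2,5-dimethoxy-3,4-dimethylbenzene
Conditions: NIS (1.05 equiv), CF3CO2H (10 mol%), MeCN, rt
Reagents that add atoms: N-iodosuccinimide, O=C1CCC(=O)N1I
Why: Electrophilic aromatic iodination of the symmetrical electron-rich arene gives a single mono-iodide because the two free positions are equivalent.

Step 6
Reactants: 9 methyl (2Z,6E,10S)-10-hydroxy-6,10-dimethyl-2-(4-methylpent-3-en-1-yl)dodeca-2,6,11-trienoate; 11 1-iodo-2,5-dimethoxy-3,4-dimethylbenzene
Product: 12 methyl (2Z,6E,10S,11E)-12-(2,5-dimethoxy-3,4-dimethylphenyl)-10-hydroxy-6,10-dimethyl-2-(4-methylpent-3-en-1-yl)dodeca-2,6,11-trienoate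
Conditions: Pd(OAc)2 (5 mol%), n-Bu4NCl, NaHCO3, DMF, 60 °C; chromatography on Et3N-washed silica
Reagents that add atoms: none
Why: Mizoroki–Heck reaction under ligand-free phase-transfer (Jeffery) conditions: the arylpalladium species adds to the terminal carbon of the vinyl carbinol, and syn β-hydride elimination can only give the (E)-styrene because the carbinol carbon carries no hydrogen; the trisubstituted alkenes do not react and the stereocentre is untouched.

Step 7
Reactants: 12 methyl (2Z,6E,10S,11E)-12-(2,5-dimethoxy-3,4-dimethylphenyl)-10-hydroxy-6,10-dimethyl-2-(4-methylpent-3-en-1-yl)dodeca-2,6,11-trienoate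
Product: 13 (2Z,6E,10S,11E)-12-(2,5-dimethoxy-3,4-dimethylphenyl)-10-hydroxy-6,10-dimethyl-2-(4-methylpent-3-en-1-yl)dodeca-2,6,11-trienoic acid
Conditions: LiOH·H2O (5 equiv), THF/MeOH/H2O (3:1:1), 40 °C; then aq. citric acid to pH 4, 0 °C
Reagents that add atoms: lithium hydroxide, [Li+].[OH-]
Why: Saponification of the methyl ester under mild conditions that do not isomerise the Z-enoate, placed here because the dimethoxyarene is base-stable whereas the later quinone and chromenol are not.

Step 8
Reactants: 13 (2Z,6E,10S,11E)-12-(2,5-dimethoxy-3,4-dimethylphenyl)-10-hydroxy-6,10-dimethyl-2-(4-methylpent-3-en-1-yl)dodeca-2,6,11-trienoic acid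
Product: 14 (2Z,6E,10S,11E)-12-(4,5-dimethyl-3,6-dioxocyclohexa-1,4-dien-1-yl)-10-hydroxy-6,10-dimethyl-2-(4-methylpent-3-en-1-yl)dodeca-2,6,11-trienoic acid
Conditions: (NH4)2Ce(NO3)6 (2.2 equiv), pyridine-2,6-dicarboxylic acid N-oxide (2.2 equiv), MeCN/H2O (2:1), 0 °C, 15 min; used at once
Reagents that add atoms: water, O
Why: Oxidative demethylation by tetravalent cerium (arene radical cation, ipso attack of water, loss of methanol) gives the p-quinone; the N-oxide ligand buffers the nitric acid so that the acid-labile, aryl-conjugated tertiary allylic alcohol does not ionise and C10 keeps its configuration.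

Step 9
Reactants: 14 (2Z,6E,10S,11E)-12-(4,5-dimethyl-3,6-dioxocyclohexa-1,4-dien-1-yl)-10-hydroxy-6,10-dimethyl-2-(4-methylpent-3-en-1-yl)dodeca-2,6,11-trienoic acid
Product: 17 (2Z,6E)-9-[(2S)-6-hydroxy-2,7,8-trimethyl-2H-chromen-2-yl]-6-methyl-2-(4-methylpent-3-en-1-yl)nona-2,6-dienoic acid, via Z-quinone 15 (not isolated), via cyclic hemiketal 16 (not isolated)
Conditions: hν (450 nm LEDs), degassed MeCN/pH 4.5 acetate buffer (9:1), 2 mM, 10 °C; then L-ascorbic acid (3 equiv), dark, rt
Reagents that add atoms: none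
Why: Proposed new method: 450 nm light excites only the alkenylquinone charge-transfer band and isomerises 14 to the twisted Z-quinone 15, whose tertiary hydroxyl then sits over the neighbouring quinone carbonyl and closes to the cyclic hemiketal 16 (O1–C8a bond, ring B), a cross-conjugated dienone that no longer absorbs at 450 nm, so the photostationary mixture drains into 16; ascorbic acid then reduces the chromenoxylium ion formed from 16 by acid-assisted loss of water (two electrons, one proton) to the chromenol, and because the C–O bond of the nerolidol carbinol is never broken the (S) centre is carried over with retention; the closest known reaction types are the photochemical E-to-Z isomerisation/lactonisation of o-hydroxycinnamic acids to coumarins and the ascorbate reduction of 8a-hydroxytocopherones to tocopherols, neither shown for an alkenylquinone carbinol.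

**Compound list**

1 | (3S,6E)-nerolidol, (3S,6E)-3,7,11-trimethyldodeca-1,6,10-trien-3-ol | CC(C)=CCC/C(C)=C/CC[C@@](O)(C)C=C | starting material
2 | (3S,6E)-10-bromo-3,7,11-trimethyldodeca-1,6-diene-3,11-diol (both C10 epimers) | CC(C)(O)C(Br)CC/C(C)=C/CC[C@@](O)(C)C=C | intermediate
3 | (3S,6E)-10,11-epoxy-3,7,11-trimethyldodeca-1,6-dien-3-ol (both C10 epimers) | CC1(C)OC1CC/C(C)=C/CC[C@@](O)(C)C=C | intermediate
4 | (3S,6E)-3,7,11-trimethyldodeca-1,6-diene-3,10,11-triol (both C10 epimers) | CC(C)(O)C(O)CC/C(C)=C/CC[C@@](O)(C)C=C | intermediate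
5 | (4E,8S)-8-hydroxy-4,8-dimethyldeca-4,9-dienal | O=CCC/C(C)=C/CC[C@@](O)(C)C=C | intermediate
6 | methyl 2-[bis(2,2,2-trifluoroethoxy)phosphoryl]acetate | COC(=O)CP(=O)(OCC(F)(F)F)OCC(F)(F)F | starting material
7 | 5-bromo-2-methylpent-2-ene | CC(C)=CCCBr | starting material
8 | methyl 2-[bis(2,2,2-trifluoroethoxy)phosphoryl]-6-methylhept-5-enoate (racemic) | COC(=O)C(CCC=C(C)C)P(=O)(OCC(F)(F)F)OCC(F)(F)F | intermediate
9 | methyl (2Z,6E,10S)-10-hydroxy-6,10-dimethyl-2-(4-methylpent-3-en-1-yl)dodeca-2,6,11-trienoate | COC(=O)/C(CCC=C(C)C)=C\CC/C(C)=C/CC[C@@](O)(C)C=C | intermediate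
10 | 1,4-dimethoxy-2,3-dimethylbenzene | COc1ccc(OC)c(C)c1C | starting material
11 | 1-iodo-2,5-dimethoxy-3,4-dimethylbenzene | COc1cc(I)c(OC)c(C)c1C | intermediate
12 | methyl (2Z,6E,10S,11E)-12-(2,5-dimethoxy-3,4-dimethylphenyl)-10-hydroxy-6,10-dimethyl-2-(4-methylpent-3-en-1-yl)dodeca-2,6,11-trienoate | COC(=O)/C(CCC=C(C)C)=C\CC/C(C)=C/CC[C@@](O)(C)/C=C/c1cc(OC)c(C)c(C)c1OC | intermediate
13 | (2Z,6E,10S,11E)-12-(2,5-dimethoxy-3,4-dimethylphenyl)-10-hydroxy-6,10-dimethyl-2-(4-methylpent-3-en-1-yl)dodeca-2,6,11-trienoic acid | OC(=O)/C(CCC=C(C)C)=C\CC/C(C)=C/CC[C@@](O)(C)/C=C/c1cc(OC)c(C)c(C)c1OC | intermediate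
14 | (2Z,6E,10S,11E)-12-(4,5-dimethyl-3,6-dioxocyclohexa-1,4-dien-1-yl)-10-hydroxy-6,10-dimethyl-2-(4-methylpent-3-en-1-yl)dodeca-2,6,11-trienoic acid | OC(=O)/C(CCC=C(C)C)=C\CC/C(C)=C/CC[C@@](O)(C)/C=C/C1=CC(=O)C(C)=C(C)C1=O | intermediate
15 | (2Z,6E,10S,11Z)-12-(4,5-dimethyl-3,6-dioxocyclohexa-1,4-dien-1-yl)-10-hydroxy-6,10-dimethyl-2-(4-methylpent-3-en-1-yl)dodeca-2,6,11-trienoic acid | OC(=O)/C(CCC=C(C)C)=C\CC/C(C)=C/CC[C@@](O)(C)/C=C\C1=CC(=O)C(C)=C(C)C1=O | intermediate
16 | (2Z,6E)-9-[(2S)-8a-hydroxy-2,7,8-trimethyl-6-oxo-6,8a-dihydro-2H-chromen-2-yl]-6-methyl-2-(4-methylpent-3-en-1-yl)nona-2,6-dienoic acid (both C8a epimers) | OC(=O)/C(CCC=C(C)C)=C\CC/C(C)=C/CC[C@@]1(C)C=CC2=CC(=O)C(C)=C(C)C2(O)O1 | intermediate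
17 | (2Z,6E)-9-[(2S)-6-hydroxy-2,7,8-trimethyl-2H-chromen-2-yl]-6-methyl-2-(4-methylpent-3-en-1-yl)nona-2,6-dienoic acid | CC(C)=CCC/C(=C/CC/C(C)=C/CC[C@@]1(C)C=Cc2cc(O)c(C)c(C)c2O1)C(=O)O | target

**Step count and risks**

Total steps: 9. Longest linear sequence: 7 steps (1, 2, 4, 6, 7, 8, 9, from nerolidol); steps 3 and 5 are one-step side branches.

Steps most likely to fail:

Step 9 (the new step). Three things can go wrong. The excited quinone carbonyl oxygen can attack the alkene and give a benzofuranol. The hydroxyl of 15 can add in conjugate fashion to the free C5 position instead of closing the hemiketal. Ascorbic acid can reduce open quinone to the hydroquinone before ring closure; that material can be re-oxidised in air and cycled again. The fallback uses known chemistry, sets out from 9 (with 11) and comes back at 17. Hydroboration of the vinyl group of 9 with 9-BBN (2.5 equiv, THF, rt) gives the alkylborane F1. B-alkyl Suzuki coupling of F1 with 11 (PdCl2(dppf), K3PO4, DMF/H2O, 50 °C) gives the saturated aryl carbinol ester F2. Oxidation with (NH4)2Ce(NO3)6 as in step 8 gives the saturated quinone ester F3. Reduction with Na2S2O4 and acid-catalysed, quinone-relayed ring closure of the hydroquinone (p-TsOH cat., 2 mol% F3, toluene, 40 °C, argon) gives the chromanol ester F4. In this closure the carbinol oxygen adds to the quinone carbonyl and the hemiketal is dehydrated and reduced by the next hydroquinone, as in the quinone-catalysed etherification of hydroquinones and the ring closure of tocopherylquinones, so the carbinol C–O bond stays intact. Acetylation (Ac2O, pyridine) gives the chromanyl acetate F5, and DDQ in refluxing dioxane dehydrogenates C3–C4 to the chromene acetate F6. LiOH (degassed THF/MeOH/H2O) then cleaves acetate and methyl ester to 17.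

Step 8. The aryl-conjugated tertiary allylic alcohol can ionise under the acidic oxidant (racemisation, allylic transposition), and the alkenylquinone can oligomerise. The fallback sets out from 13 and comes back at 14. Constant-current anodic oxidation of 13 in 1% KOH/MeOH (Pt anode, undivided cell, 0 °C) gives, under basic conditions, the quinone bis(dimethyl ketal) F7. Brief hydrolysis on wet silica impregnated with oxalic acid in CH2Cl2 at 0 °C, where the ring is no longer electron-rich and the carbinol no longer ionises easily, gives 14.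

Step 4. The α-branched phosphonate may react sluggishly or with eroded Z-selectivity, and the geometry cannot be corrected later. The fallback sets out from 5 and comes back at 9. Olefination of 5 with the bromophosphonate F8 (from 6 with NaH and NBS; t-BuOK, 18-crown-6, THF, −78 °C) gives the (E)-α-bromo enoate F9, in which the ester is already cis to the chain. Negishi coupling with homoprenylzinc bromide F10 (from 7, Zn dust, LiCl, THF; 2.2 equiv) and PdCl2(dppf) replaces bromine with retention of alkene geometry and gives 9.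

**Further compounds**

F1 | step 9 | methyl (2Z,6E,10R)-12-(9-borabicyclo[3.3.1]nonan-9-yl)-10-hydroxy-6,10-dimethyl-2-(4-methylpent-3-en-1-yl)dodeca-2,6-dienoate (same arrangement in space as 9; the descriptor changes by the priority rules only) | COC(=O)/C(CCC=C(C)C)=C\CC/C(C)=C/CC[C@@](O)(C)CCB1C2CCCC1CCC2
F2 | step 9 | methyl (2Z,6E,10S)-12-(2,5-dimethoxy-3,4-dimethylphenyl)-10-hydroxy-6,10-dimethyl-2-(4-methylpent-3-en-1-yl)dodeca-2,6-dienoate | COC(=O)/C(CCC=C(C)C)=C\CC/C(C)=C/CC[C@@](O)(C)CCc1cc(OC)c(C)c(C)c1OC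
F3 | step 9 | methyl (2Z,6E,10S)-12-(4,5-dimethyl-3,6-dioxocyclohexa-1,4-dien-1-yl)-10-hydroxy-6,10-dimethyl-2-(4-methylpent-3-en-1-yl)dodeca-2,6-dienoate | COC(=O)/C(CCC=C(C)C)=C\CC/C(C)=C/CC[C@@](O)(C)CCC1=CC(=O)C(C)=C(C)C1=O
F4 | step 9 | methyl (2Z,6E)-9-[(2S)-6-hydroxy-2,7,8-trimethyl-3,4-dihydro-2H-chromen-2-yl]-6-methyl-2-(4-methylpent-3-en-1-yl)nona-2,6-dienoate | COC(=O)/C(CCC=C(C)C)=C\CC/C(C)=C/CC[C@@]1(C)CCc2cc(O)c(C)c(C)c2O1
F5 | step 9 | methyl (2Z,6E)-9-[(2S)-6-acetoxy-2,7,8-trimethyl-3,4-dihydro-2H-chromen-2-yl]-6-methyl-2-(4-methylpent-3-en-1-yl)nona-2,6-dienoate | COC(=O)/C(CCC=C(C)C)=C\CC/C(C)=C/CC[C@@]1(C)CCc2cc(OC(C)=O)c(C)c(C)c2O1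
F6 | step 9 | methyl (2Z,6E)-9-[(2S)-6-acetoxy-2,7,8-trimethyl-2H-chromen-2-yl]-6-methyl-2-(4-methylpent-3-en-1-yl)nona-2,6-dienoate | COC(=O)/C(CCC=C(C)C)=C\CC/C(C)=C/CC[C@@]1(C)C=Cc2cc(OC(C)=O)c(C)c(C)c2O1
F7 | step 8 | (2Z,6E,10S,11E)-10-hydroxy-6,10-dimethyl-2-(4-methylpent-3-en-1-yl)-12-(3,3,6,6-tetramethoxy-4,5-dimethylcyclohexa-1,4-dien-1-yl)dodeca-2,6,11-trienoic acid | OC(=O)/C(CCC=C(C)C)=C\CC/C(C)=C/CC[C@@](O)(C)/C=C/C1=CC(OC)(OC)C(C)=C(C)C1(OC)OC
F8 | step 4 | methyl 2-bromo-2-[bis(2,2,2-trifluoroethoxy)phosphoryl]acetate | COC(=O)C(Br)P(=O)(OCC(F)(F)F)OCC(F)(F)F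
F9 | step 4 | methyl (2E,6E,10S)-2-bromo-10-hydroxy-6,10-dimethyldodeca-2,6,11-trienoate | COC(=O)/C(Br)=C\CC/C(C)=C/CC[C@@](O)(C)C=C
F10 | step 4 | (4-methylpent-3-en-1-yl)zinc bromide | CC(C)=CCC[Zn]Br
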